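## Structural features

Curlignan is a 2,3-dihydrobenzofuran neolignan: a benzene ring (ring A) is fused through C3a and C7a to a dihydrofuran ring made of O1, C2 and C3. Ring A carries a methyl ester at C5 and a methoxy group at C7; C2 carries a 4-hydroxy-3-methoxyphenyl (guaiacyl) ring and C3 a hydroxymethyl group. C2 (S) and C3 (R) are adjacent stereocentres, with the aryl and hydroxymethyl groups trans. The C2–O1 bond is a benzylic aryl ether para to a phenol, so strong acid, strong base or prolonged hydrogenolysis can open the ring. C3 is epimerisable whenever it is alpha to a carbonyl group, and the C5 methyl benzoate must survive the reduction that makes the C3 hydroxymethyl group. The real difficulty is twofold: absolute control at C2 together with the trans relation to C3, and telling apart two carbons at the carboxyl oxidation level (C5 stays an ester, the C3 substituent ends as an alcohol). The key step uses the C2–H bond of an open-chain aryl benzyl ether: it is benzylic, alpha to O1, and 1,5-related to a carbene carbon placed on C3a, the future C3.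

## Logic of the disconnections

10 to 9: the C3 hydroxymethyl group is traced back to a free carboxylic acid; no skeletal bond is cut. A free acid is reduced by borane beside a methyl benzoate, which solves the differentiation of the two carboxyl carbons. The forward step must be non-basic (C3 of 9 is alpha to a carboxyl group) and must leave the C5 ester and C2–O1 alone.

9 to 8: two O–CH2Ph bonds are cut, the benzyl ester at C3 and the benzyl ether of the phenol. Using benzyl for both lets one neutral operation unmask acid and phenol, and the benzyl ester is what marks the C3 carboxyl as different from the C5 methyl ester. The forward hydrogenolysis must stop before it reaches the ring C2–O1 bond.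

8 to 6 (through 7): the C2–C3 bond is cut. This opens the dihydrofuran ring and removes both stereocentres, leaving an achiral aryl benzyl ether with a diazo ester on the future C3. The forward step must choose one of two enantiotopic methylene hydrogens (catalyst control), must prefer the 1,5 C–H bond over every other reactive site, and must move the kinetic cis ester 7 to the trans ester 8 without disturbing C2.

6 to 4 and 5: the bond between the aromatic carbon (future C3a) and the diazo carbon is cut. This is convergent and gives the aryldiazoacetate in one operation from an aryl iodide, without a separate arylacetate synthesis and diazo transfer. The forward coupling must keep the diazo group intact in the presence of palladium.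

4 to 2 and 3: the O–CH2 ether bond (future O1–C2) is cut, giving an iodophenol and a benzylic alcohol. The alcohol is used directly, so no benzyl chloride has to be made or handled. The forward step must alkylate a phenol oxygen flanked by iodine and methoxy.

2 to 1: the C–I bond is cut. The phenol of 1 directs an electrophile to its only free ortho position, the para position being blocked; the forward step must stop at mono-iodination.

## Other disconnections considered

Alternative 1: The cut removes ring A altogether, at C3a–C4 and C7a–C7. The dihydrofuran ring with both stereocentres would come first as the trans γ-lactone A2 (its C5 and C4 are the later C2 and C3), and ring A would be built onto it.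
- Forward step: the tert-butyldimethylsilyl ketene acetal A3 of A2 adds as an electron-rich dienophile to methyl 3-bromocoumalate A4 (inverse electron demand). The nucleophilic α-carbon bonds to C6 of the pyrone and the ketene acetal carbon to C3. The bridged adduct then loses carbon dioxide (retro-Diels–Alder) and tert-butyldimethylsilanol (elimination) to give the 7-bromo ester A1.
- In favour: C2 and C3 are fixed in a lactone by well-tried chemistry before any sensitive benzylic aryl ether exists. C3 is never alpha to a carbonyl once A2 is made, so it cannot epimerise. The polarity of A3 and A4 dictates the regiochemistry.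
- Better than the chosen plan: no diazo compound and no rhodium are needed (safety, cost), and only one ester is ever present, so the two carboxyl carbons need not be told apart.
- Against: C7 arrives as bromide and must be converted into the methyl ether by a copper-mediated methoxylation (CuI, NaOMe) next to O1. Enantiopure A2 costs several steps, and silyl and benzyl groups must be removed at the end, so the count would be roughly twice that of the chosen route. A3 is a hindered, hydrolytically labile ketene acetal, and loss of carbon dioxide usually needs heat.
- Comparison: mechanistically both plans are well founded. Structurally the chosen plan is more direct: it keeps the intact vanillate ring and makes the ring and both stereocentres in one operation.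

Alternative 2: The cut is at C3–H and at the C–O bond of the hydroxymethyl group (a C–Si bond in the synthetic direction), with O1–C2 left for a later closure. The precursor is the hydrodimethylsilyl ether A6 of a 2-aryl allylic alcohol, whose single carbinol centre could come from an asymmetric ketone reduction.
- Forward step: H2PtCl6 catalyses a 5-endo intramolecular hydrosilylation of the 1,1-disubstituted alkene, delivering hydrogen to the future C3 and silicon to the terminal carbon. This gives the cis-4,5-disubstituted oxasilolane A5, and Tamao–Fleming oxidation would then give the syn diol A7.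
- Better than the chosen plan: the hydroxymethyl carbon arrives at the alcohol oxidation level, so no ester has to be differentiated from the C5 ester; no diazo compound is involved.
- Equal: stereocontrol through a small cyclic transition state from one existing centre is as credible as catalyst control.
- Against: the carbinol carbon of A5 and A7 has the spatial arrangement of C2 in the target, so O1–C2 must close with net retention. An SN2 closure (Mitsunobu) would invert and give the cis isomer. An ionising closure through the p-alkoxybenzyl cation discards the centre used for the relay and relies on C3 alone to restore trans. The methoxymethyl ether must be removed with acid next to that labile benzylic alcohol. The alkene of A6 is an α-arylstyrene, for which diastereoselectivity is less secure than for alkyl cases.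
- Comparison: about nine or ten steps (allylic alcohol, silylation, hydrosilylation, oxidation, unmasking, closure, debenzylation), clearly longer than the chosen plan, which closes the ring and sets both centres at once.

Alternative 3: The cut is C3–C3a, read as the result of a 1,2-shift. The precursor is the (2S)-flavanone A9, in which ring A is still bonded to the carbonyl carbon.
- Forward step: PhI(OAc)2 with H2SO4 in trimethyl orthoformate converts the ketone into its enol ether and ketal. A trivalent iodine group adds to C3 anti to the C2 aryl group, and ring A migrates from the ketal carbon to C3 as iodobenzene leaves. The pyranone contracts to the dihydrofuran and the former carbonyl carbon becomes the methyl ester of A8.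
- In favour: A9 is reached in few steps from an acetophenone and an aldehyde.
- Better than the chosen plan: the trans relation follows directly from the anti migration, with no base-mediated equilibration; A8 holds a single ester, which can be reduced to the hydroxymethyl group without differentiation; no diazo compound is used.
- Against: the medium is strongly acidic and oxidising while ring B is an electron-rich guaiacyl ether. Migration of ring B (to an isoflavone), dehydrogenation to the flavone and attack on ring B all compete. Acid can open the flavanone reversibly to the chalcone and erode C2. Ring A must carry bromine in place of the ester, because an ester would slow the migration and give two indistinguishable methyl esters. This adds a palladium-catalysed methoxycarbonylation with carbon monoxide (Pd(OAc)2, CO, MeOH) at the end, a toxic gas that offsets part of the safety gain.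
- Comparison: about eight steps against six. The key step is less predictable on this substitution pattern than the carbene insertion, whose site is fixed by geometry.

Key step: step 4

Assumption: the sense of induction is assigned by analogy. In the parent aryl benzyl ether diazoacetates the S ligand series of the phthaloyl-tert-leucinate catalysts is taken to favour the (2R) ether carbon, so the route is written with the mirror-image catalyst Rh2(R-PTTL)4 (dirhodium tetrakis[N-phthaloyl-(R)-tert-leucinate], from D-tert-leucine); the S catalyst would be used if the sense proved opposite on this substrate.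

Step 1
Reactants: 1 methyl vanillate (methyl 4-hydroxy-3-methoxybenzoate)
Product: 2 methyl 4-hydroxy-3-iodo-5-methoxybenzoate
Conditions: NIS (1.05 equiv), TsOH·H2O (10 mol%), MeCN, 0 °C to rt
Reagents that add atoms: N-iodosuccinimide, O=C1CCC(=O)N1I
Why: Electrophilic aromatic iodination; the phenol directs to its only free ortho position, the para position being blocked by the ester, and the acid activates NIS so that one equivalent suffices. No stereocentre is formed.

Step 2
Reactants: 2 methyl 4-hydroxy-3-iodo-5-methoxybenzoate; 3 4-benzyloxy-3-methoxybenzyl alcohol
Product: 4 methyl 4-[(4-benzyloxy-3-methoxyphenyl)methoxy]-3-iodo-5-methoxybenzoate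
Conditions: PPh3 (1.3 equiv), DIAD (1.3 equiv, added last), THF, 0 °C to rt
Reagents that add atoms: none
Why: Mitsunobu etherification; the phenol, acidified by the ortho iodine and para ester, protonates the betaine, and its phenoxide displaces the alkoxyphosphonium ion at the primary benzylic carbon. Using the alcohol directly saves the step to the electron-rich benzyl chloride and avoids handling that alkylating agent.

Step 3
Reactants: 4 methyl 4-[(4-benzyloxy-3-methoxyphenyl)methoxy]-3-iodo-5-methoxybenzoate; 5 benzyl diazoacetate (commercial solution in toluene, not concentrated)
Product: 6 benzyl 2-diazo-2-[2-(4-benzyloxy-3-methoxybenzyloxy)-3-methoxy-5-(methoxycarbonyl)phenyl]acetate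
Conditions: Pd(PPh3)4 (5 mol%), Ag2CO3 (0.5 equiv), Et3N (1.3 equiv), toluene, rt, dark
Reagents that add atoms: none
Why: Palladium-catalysed cross-coupling of an aryl iodide with an acceptor diazo compound that keeps the diazo group: zerovalent palladium adds into the C–I bond, silver removes iodide, the nucleophilic diazo carbon is palladated with loss of its proton to the base, and reductive elimination forms the aryl–C(N2) bond. Room temperature keeps both the diazo ester and the product from decomposing to a palladium carbene.

Step 4
Reactants: 6 benzyl 2-diazo-2-[2-(4-benzyloxy-3-methoxybenzyloxy)-3-methoxy-5-(methoxycarbonyl)phenyl]acetate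
Product: 8 3-benzyl 5-methyl (2S,3S)-2-(4-benzyloxy-3-methoxyphenyl)-7-methoxy-2,3-dihydrobenzofuran-3,5-dicarboxylate (trans), via cis diester 7 (not isolated)
Conditions: Rh2(R-PTTL)4 (1–2 mol%), toluene, −60 °C, slow addition of 6; then DBU (0.5 equiv), −60 °C to rt
Reagents that add atoms: none
Why: Rh2(R-PTTL)4, a divalent rhodium carboxylate dimer, decomposes the diazo group of 6 with loss of N2 to a rhodium-bound donor/acceptor carbene at the future C3. The carbene inserts into one C–H bond of the ether methylene in a concerted but asynchronous three-centre transition state with hydride-shift character, stabilised by O1 and the electron-rich aryl group; the closest known reaction type is the enantioselective intramolecular 1,5 C–H insertion of aryldiazoacetates into benzylic ether C–H bonds under chiral dirhodium tetracarboxylate catalysis, which gives cis-2-aryl-2,3-dihydrobenzofuran-3-carboxylates. The dihydrofuran ring closes in this insertion by formation of C2–C3 through a five-membered array (carbene carbon, C3a, C7a, O1, CH2). C2 is set by the catalyst: the phthalimido wall of the ligands lets only one of the two enantiotopic methylene hydrogens reach the carbene, and the R ligand series is chosen to give (2S). C3 is first formed cis to the aryl group (kinetic product 7) and is then corrected by DBU, which enolises the doubly activated C3–H (ester and ring A) so that reprotonation settles on the more stable trans ester 8 under the control of C2, which has no acidic hydrogen and stays fixed. Site selectivity is needed against the benzyl ester CH2 (four-membered array), the remote O-benzyl CH2 and the guaiacyl π-system (six- or seven-membered arrays); the 1,5 geometry and the double activation of the target C–H secure it, and low temperature with slow addition holds down carbene dimerisation. Ring opening by β-elimination of the phenoxide from the enolate is disfavoured because the enolate π-system is nearly orthogonal to the C2–O1 bond within the five-membered ring (the reverse of a 5-endo-trig closure).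

Step 5
Reactants: 8 3-benzyl 5-methyl (2S,3S)-2-(4-benzyloxy-3-methoxyphenyl)-7-methoxy-2,3-dihydrobenzofuran-3,5-dicarboxylate
Product: 9 (2S,3S)-2-(4-hydroxy-3-methoxyphenyl)-7-methoxy-5-(methoxycarbonyl)-2,3-dihydrobenzofuran-3-carboxylic acid
Conditions: H2 (1 atm), 10% Pd/C, EtOAc, rt, stopped after uptake of 2 equiv H2
Reagents that add atoms: none
Why: Catalytic hydrogenolysis cleaves the primary benzyl ester and the primary aryl benzyl ether quickly, whereas the ring C2–O1 bond, a hindered secondary benzylic ether, should react much more slowly. The neutral medium leaves the C3 stereocentre and the methyl ester untouched.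

Step 6
Reactants: 9 (2S,3S)-2-(4-hydroxy-3-methoxyphenyl)-7-methoxy-5-(methoxycarbonyl)-2,3-dihydrobenzofuran-3-carboxylic acid
Product: 10 curlignan, methyl (2S,3R)-2-(4-hydroxy-3-methoxyphenyl)-3-(hydroxymethyl)-7-methoxy-2,3-dihydrobenzofuran-5-carboxylate
Conditions: BH3·SMe2 (3 equiv), THF, 0 °C to rt; then H2O, 0 °C
Reagents that add atoms: none
Why: Chemoselective borane reduction of a carboxylic acid through its acyloxyborane; methyl benzoates are inert to borane at this temperature, and the phenol is only borylated and is released on work-up. The conditions are non-basic, so C3 keeps its configuration; its descriptor changes from S to R only because the substituent priorities change.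

Compound list
1 | methyl vanillate (methyl 4-hydroxy-3-methoxybenzoate) | COC(=O)c1ccc(O)c(OC)c1 | starting material
2 | methyl 4-hydroxy-3-iodo-5-methoxybenzoate | COC(=O)c1cc(I)c(O)c(OC)c1 | intermediate
3 | 4-benzyloxy-3-methoxybenzyl alcohol | COc1cc(CO)ccc1OCc1ccccc1 | starting material
4 | methyl 4-[(4-benzyloxy-3-methoxyphenyl)methoxy]-3-iodo-5-methoxybenzoate | COC(=O)c1cc(I)c(OCc2ccc(OCc3ccccc3)c(OC)c2)c(OC)c1 | intermediate
5 | benzyl diazoacetate | [N-]=[N+]=CC(=O)OCc1ccccc1 | starting material
6 | benzyl 2-diazo-2-[2-(4-benzyloxy-3-methoxybenzyloxy)-3-methoxy-5-(methoxycarbonyl)phenyl]acetate | COC(=O)c1cc(OC)c(OCc2ccc(OCc3ccccc3)c(OC)c2)c(c1)C(=[N+]=[N-])C(=O)OCc1ccccc1 | intermediate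
7 | 3-benzyl 5-methyl (2S,3R)-2-(4-benzyloxy-3-methoxyphenyl)-7-methoxy-2,3-dihydrobenzofuran-3,5-dicarboxylate (cis) | COC(=O)c1cc(OC)c2c(c1)[C@@H](C(=O)OCc1ccccc1)[C@@H](c1ccc(OCc3ccccc3)c(OC)c1)O2 | intermediate (not isolated)
8 | 3-benzyl 5-methyl (2S,3S)-2-(4-benzyloxy-3-methoxyphenyl)-7-methoxy-2,3-dihydrobenzofuran-3,5-dicarboxylate (trans) | COC(=O)c1cc(OC)c2c(c1)[C@H](C(=O)OCc1ccccc1)[C@@H](c1ccc(OCc3ccccc3)c(OC)c1)O2 | intermediate
9 | (2S,3S)-2-(4-hydroxy-3-methoxyphenyl)-7-methoxy-5-(methoxycarbonyl)-2,3-dihydrobenzofuran-3-carboxylic acid | COC(=O)c1cc(OC)c2c(c1)[C@H](C(=O)O)[C@@H](c1ccc(O)c(OC)c1)O2 | intermediate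
10 | curlignan, methyl (2S,3R)-2-(4-hydroxy-3-methoxyphenyl)-3-(hydroxymethyl)-7-methoxy-2,3-dihydrobenzofuran-5-carboxylate | COC(=O)c1cc(OC)c2c(c1)[C@H](CO)[C@@H](c1ccc(O)c(OC)c1)O2 | target

Total step count: 6. Longest linear sequence: 6 steps (1 to 10).

Least certain steps

Step 4 (key step). The most likely failure is insufficient or wrongly directed enantiocontrol at C2. The C–H bond is strongly activated by oxygen and a p-alkoxyaryl group, which makes the transition state early and hydride-transfer-like and so less sensitive to the ligand wall. The benzyl ester is also larger than the methyl esters on which this reaction type is best established, and the sense of induction rests on analogy. A second risk is loss of material by base-induced ring opening during the DBU equilibration, since the leaving phenoxide is stabilised by the para ester. The fallback replaces catalyst control by a resolution and sets out from 6. Rh2(OAc)4 in CH2Cl2 at rt, followed by DBU in the same flask, should give first the racemic cis diester F1 and then the racemic trans diester F2. Hydrogenolysis as in step 5 should give the racemic trans acid F3. Crystallisation with the appropriate hand of 1-phenylethylamine from an alcohol solvent should deposit the diastereomeric salt F4 of the (2S,3S) acid as the less soluble one. Dilute HCl then liberates 9, where the route is rejoined.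

Step 3. The most likely failure is loss of the diazo function under palladium: zerovalent palladium can decompose the diazo ester or the product to a palladium carbene, and coupling at an iodide that has an alkoxy group ortho to it is slower than in unhindered cases. The fallback sets out from 4 and uses a Negishi-type α-arylation with the Reformatsky reagent BrZnCH2CO2Bn (from benzyl bromoacetate and Zn; Pd2(dba)3, XPhos, THF, 60 °C). This should give benzyl 2-[2-(4-benzyloxy-3-methoxybenzyloxy)-3-methoxy-5-(methoxycarbonyl)phenyl]acetate F5. Regitz diazo transfer (4-acetamidobenzenesulfonyl azide, DBU, MeCN, 0 °C to rt) then leads back to 6.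

Step 5. The most likely failure is over-reduction: hydrogenolysis may continue into the ring C2–O1 bond, which is itself a benzylic aryl ether and becomes more electron-rich once the phenol is free. The fallback changes the cleavage mechanism and sets out from 8. BCl3 with pentamethylbenzene as a cation scavenger in CH2Cl2 at −78 °C should remove the benzyl ester and the aryl benzyl ether by Lewis-acid cleavage, the benzyl cations being taken up by the scavenger. The ring oxygen, conjugated to the ester-bearing ring A, is the least basic ether oxygen. This returns directly to 9 and creates no new compound.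

Step 2. The most likely failure is slow etherification, because the phenol oxygen is flanked by iodine and methoxy; the activated electron-rich benzylic alcohol may then be consumed by alkylation of the reduced azodicarboxylate or by self-condensation. The fallback sets out from 3: SOCl2 in CH2Cl2 at 0 °C should give 4-benzyloxy-3-methoxybenzyl chloride F6, which is used at once in a Williamson alkylation of 2 (K2CO3, DMF, rt) and rejoins the route at 4.

## Further compounds

F1 | step 4 | racemic cis diester, 3-benzyl 5-methyl (2S,3R)/(2R,3S)-2-(4-benzyloxy-3-methoxyphenyl)-7-methoxy-2,3-dihydrobenzofuran-3,5-dicarboxylate | COC(=O)c1cc(OC)c2c(c1)[C@@H](C(=O)OCc1ccccc1)[C@@H](c1ccc(OCc3ccccc3)c(OC)c1)O2.COC(=O)c1cc(OC)c2c(c1)[C@H](C(=O)OCc1ccccc1)[C@H](c1ccc(OCc3ccccc3)c(OC)c1)O2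
F2 | step 4 | racemic trans diester, 3-benzyl 5-methyl (2S,3S)/(2R,3R)-2-(4-benzyloxy-3-methoxyphenyl)-7-methoxy-2,3-dihydrobenzofuran-3,5-dicarboxylate | COC(=O)c1cc(OC)c2c(c1)[C@H](C(=O)OCc1ccccc1)[C@@H](c1ccc(OCc3ccccc3)c(OC)c1)O2.COC(=O)c1cc(OC)c2c(c1)[C@@H](C(=O)OCc1ccccc1)[C@H](c1ccc(OCc3ccccc3)c(OC)c1)O2
F3 | step 4 | racemic trans acid, (2S,3S)/(2R,3R)-2-(4-hydroxy-3-methoxyphenyl)-7-methoxy-5-(methoxycarbonyl)-2,3-dihydrobenzofuran-3-carboxylic acid | COC(=O)c1cc(OC)c2c(c1)[C@H](C(=O)O)[C@@H](c1ccc(O)c(OC)c1)O2.COC(=O)c1cc(OC)c2c(c1)[C@@H](C(=O)O)[C@H](c1ccc(O)c(OC)c1)O2
F4 | step 4 | 1-phenylethylammonium (2S,3S)-2-(4-hydroxy-3-methoxyphenyl)-7-methoxy-5-(methoxycarbonyl)-2,3-dihydrobenzofuran-3-carboxylate (hand of the amine not drawn) | COC(=O)c1cc(OC)c2c(c1)[C@H](C(=O)[O-])[C@@H](c1ccc(O)c(OC)c1)O2.CC([NH3+])c1ccccc1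
F5 | step 3 | benzyl 2-[2-(4-benzyloxy-3-methoxybenzyloxy)-3-methoxy-5-(methoxycarbonyl)phenyl]acetate | COC(=O)c1cc(OC)c(OCc2ccc(OCc3ccccc3)c(OC)c2)c(c1)CC(=O)OCc1ccccc1
F0 | step 5 | none | none
F6 | step 2 | 4-benzyloxy-3-methoxybenzyl chloride | COc1cc(CCl)ccc1OCc1ccccc1
A1 | alternative 1 | methyl (2S,3R)-2-(4-benzyloxy-3-methoxyphenyl)-7-bromo-3-(tert-butyldimethylsilyloxymethyl)-2,3-dihydrobenzofuran-5-carboxylate | COC(=O)c1cc(Br)c2c(c1)[C@H](CO[Si](C)(C)C(C)(C)C)[C@@H](c1ccc(OCc3ccccc3)c(OC)c1)O2
A2 | alternative 1 | (4R,5S)-5-(4-benzyloxy-3-methoxyphenyl)-4-(tert-butyldimethylsilyloxymethyl)oxolan-2-one | O=C1C[C@H](CO[Si](C)(C)C(C)(C)C)[C@@H](c2ccc(OCc3ccccc3)c(OC)c2)O1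
A3 | alternative 1 | tert-butyldimethylsilyl ketene acetal of A2, 5-(4-benzyloxy-3-methoxyphenyl)-2-(tert-butyldimethylsilyloxy)-4-(tert-butyldimethylsilyloxymethyl)-4,5-dihydrofuran | CC(C)(C)[Si](C)(C)OC1=C[C@H](CO[Si](C)(C)C(C)(C)C)[C@@H](c2ccc(OCc3ccccc3)c(OC)c2)O1
A4 | alternative 1 | methyl 3-bromocoumalate (methyl 3-bromo-2-oxo-2H-pyran-5-carboxylate) | COC(=O)C1=COC(=O)C(Br)=C1
A5 | alternative 2 | methyl 3-[(4S,5S)-5-(4-benzyloxy-3-methoxyphenyl)-2,2-dimethyl-1,2-oxasilolan-4-yl]-5-methoxy-4-(methoxymethoxy)benzoate | COC(=O)c1cc(OC)c(OCOC)c(c1)[C@H](C4)[C@@H](c1ccc(OCc2ccccc2)c(OC)c1)O[Si]4(C)C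
A6 | alternative 2 | methyl 3-{1-[(R)-(4-benzyloxy-3-methoxyphenyl)(dimethylsilyloxy)methyl]ethenyl}-5-methoxy-4-(methoxymethoxy)benzoate | COC(=O)c1cc(OC)c(OCOC)c(c1)C(=C)[C@@H](c1ccc(OCc2ccccc2)c(OC)c1)O[SiH](C)C
A7 | alternative 2 | methyl 3-[(1S,2R)-1-(4-benzyloxy-3-methoxyphenyl)-1,3-dihydroxypropan-2-yl]-5-methoxy-4-(methoxymethoxy)benzoate (syn diol) | COC(=O)c1cc(OC)c(OCOC)c(c1)[C@H](CO)[C@H](O)c1ccc(OCc2ccccc2)c(OC)c1
A8 | alternative 3 | methyl (2S,3S)-2-(4-benzyloxy-3-methoxyphenyl)-5-bromo-7-methoxy-2,3-dihydrobenzofuran-3-carboxylate | Brc1cc(OC)c2c(c1)[C@H](C(=O)OC)[C@@H](c1ccc(OCc3ccccc3)c(OC)c1)O2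
A9 | alternative 3 | (2S)-2-(4-benzyloxy-3-methoxyphenyl)-6-bromo-8-methoxychroman-4-one | O=C1C[C@@H](c2ccc(OCc3ccccc3)c(OC)c2)Oc2c(OC)cc(Br)cc21
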